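The number to beat is 0.693, the drop in ln[starting material] that halves it, call it the price, and two chemists at the blackboard dispute whether the catalyst charge can pay it.

starting material 0.10 M; reagent 0.0700 M; protic impurity 0.0300 M; free catalyst 15 mM

    free catalyst → spent catalyst (k1 = 0.094 h⁻¹)
    starting material + free catalyst ⇌ free catalyst + open intermediate (K2 = 1.1, k2 = 11 M⁻¹ h⁻¹)
    starting material + protic impurity → quenched substrate (k3 = 2.4 M⁻¹ h⁻¹)
    free catalyst + open intermediate ⇌ catalyst intermediate (K4 = 4.3 M⁻¹, k4 = 41 M⁻¹ h⁻¹)
    reagent + catalyst intermediate → free catalyst + product (k5 = 250 M⁻¹ h⁻¹)

- the form that holds most of the catalyst when 50% of the starting material are converted (spent catalyst / catalyst intermediate / free catalyst)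
- its share of the catalyst then
- factor on the rate of making product when 50% of the starting material are converted if reagent is charged twice over
- factor on the rate when 50% of the starting material are converted if free catalyst is charged at 3.0 mM instead

They agree on one point. With reagent as charged, catalyst intermediate is cleared at 17.5 h⁻¹ per intermediate, faster than free catalyst would be captured even with the whole 0.10 M present as open intermediate, 4.10 h⁻¹. So free catalyst is the resting state of the round.

The first chemist says the round stays intact: free catalyst keeps its charge, and the rate follows the load, a factor of 0.200 at 3.0 mM.

The second chemist, whose reckoning I share, divides one rate by another. Free catalyst dies at 0.094 h⁻¹ times [free catalyst], and starting material opens at 11 M⁻¹ h⁻¹ times [starting material][free catalyst]. In the quotient time drops out, and so does [free catalyst]: the fall in ln[starting material] equals 11 M⁻¹ h⁻¹/0.094 h⁻¹ times the fall in [free catalyst]. I call the whole charge's worth of this the reach, the natural-log drop in [starting material] that a catalyst charge buys by the forward step of opening before it is spent: 1.76 at 15 mM.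

Reach exceeds the price, and paying it leaves 60.5% of the catalyst free. That is my figure, for the forward step of opening alone; the protic impurity also removes starting material, at 0.0720 h⁻¹ against 0.165 h⁻¹ for opening at the start, which pushes the share up, while the back step of opening pushes it down.

At 3.0 mM the reach is 0.351, below the price. The forward step of opening then takes the starting material down to 70.4% of its charge, so the halving must lean on the impurity. I expect a factor below the first chemist's 0.200.

The forecast sides with the second chemist: free catalyst at 64% (60% to 68%), reagent factor 1.12 (1.05 to 1.2), load factor 0.012 (0.003 to 0.04), on the ground that “Free catalyst decays to about 9.6 mM”.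

The simulation gives free catalyst at 64.7%, spent catalyst 33.3%, catalyst intermediate 1.98%, reagent factor 1.16 and load factor 0.0111, so the second chemist wins. The first chemist's intact round suits spans short against the catalyst half-life of 7.37 h: in the 15 mM flask at 0.250 d, shorter than that, spent catalyst already stood at 42.3%. That flask, with reach 1.76, came to the halving with free catalyst at 64.7%. In the 3.0 mM flask, with reach 0.351, free catalyst held 4.33% of the catalyst at the same conversion.

The constants come from no measurement; the flask was simulated.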